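**Retrosynthetic overview**
1. The tertiary C–OOH bond is made last: the (2Z,4E)-dienyl hydroperoxide comes from the skipped (2Z)-2,5-diene by aerobic hydroperoxidation with allylic shift.
2. The cyclopentenone (ring B, formed last) comes from ring-closing metathesis of a dienone, made by vinyl Grignard opening of a cis-fused δ-lactone; the lactone comes from an Ireland–Claisen rearrangement that sets the cis methyl/alkyl pair.
3. The tertiary carbinol and its neighbour come from a Sharpless epoxidation of a cyclopentenylmethanol (C–O) followed by SN2 opening with an acetate enolate.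
4. The side chain comes from a Z-selective Wittig reaction of a methyl ketone; the cyclopentane (ring A, formed first) comes from an enantioselective phosphine-catalysed (3+2) annulation of an allenoate with methyl vinyl ketone.
5. Ring order: ring A, then the temporary lactone, then ring B.

Assumption: the SMILES is read literally, i.e. a (2Z,4E)-diene and a cis 4-methyl/5-cyclopentyl pair on the cyclopentenone.

**Route**

Step 1
Reactants: 1 ethyl buta-2,3-dienoate; 2 but-3-en-2-one
Product: 3 ethyl (4S)-4-acetylcyclopent-1-ene-1-carboxylate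
Conditions: 4-tert-butyl-4,5-dihydro-3H-dinaphtho[2,1-c:1',2'-e]phosphepine (10 mol %; the antipode that gives 4S is used), toluene, 0 to 20 °C, slow addition of 2
Reagents that add atoms: none
Why: Lu phosphine-catalysed (3+2) annulation: the phosphine–allenoate zwitterion adds through its α-carbon to the enone, so the acetyl group lands on C4 of the cyclopentene ester, and the chiral phosphepine sets C4 as S.

Step 2
Reactants: 4 5-bromo-2-methylpent-2-ene
Product: 5 (4-methylpent-3-en-1-yl)triphenylphosphonium bromide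
Conditions: PPh3, MeCN, reflux
Reagents that add atoms: triphenylphosphane, c1ccc(cc1)P(c1ccccc1)c1ccccc1
Why: SN2 quaternisation of the phosphane by a primary bromide.

Step 3
Reactants: 3 ethyl (4S)-4-acetylcyclopent-1-ene-1-carboxylate; 5 (4-methylpent-3-en-1-yl)triphenylphosphonium bromide
Product: 7 ethyl (4S)-4-[(2Z)-6-methylhepta-2,5-dien-2-yl]cyclopent-1-ene-1-carboxylate, via phosphorus ylide 6 (not isolated)
Conditions: 5, KN(SiMe3)2, THF, −78 to 0 °C; then 3, −78 to 20 °C
Reagents that add atoms: none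
Why: Wittig olefination: the salt-free non-stabilised ylide attacks the methyl ketone faster than the enoate and places the chain cis to the larger ring substituent (as in the Wittig route to (Z)-α-bisabolene); the minor E isomer is removed by chromatography.

Step 4
Reactants: 7 ethyl (4S)-4-[(2Z)-6-methylhepta-2,5-dien-2-yl]cyclopent-1-ene-1-carboxylate
Product: 8 [(4S)-4-[(2Z)-6-methylhepta-2,5-dien-2-yl]cyclopent-1-en-1-yl]methanol
Conditions: i-Bu2AlH (2.5 equiv), CH2Cl2, −78 °C; aq. KNaC4H4O6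
Reagents that add atoms: none
Why: 1,2-reduction of the conjugated ester to the allylic alcohol; the isolated alkenes and C4 are untouched.

Step 5
Reactants: 8 [(4S)-4-[(2Z)-6-methylhepta-2,5-dien-2-yl]cyclopent-1-en-1-yl]methanol
Product: 9 [(1S,3S,5S)-3-[(2Z)-6-methylhepta-2,5-dien-2-yl]-6-oxabicyclo[3.1.0]hexan-1-yl]methanol
Conditions: Ti(OiPr)4 (10 mol %), L-(+)-diethyl tartrate (12 mol %), t-BuOOH, 4 Å molecular sieves, CH2Cl2, −20 °C
Reagents that add atoms: tert-butyl hydroperoxide, CC(C)(C)OO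
Why: Katsuki–Sharpless asymmetric epoxidation: only the allylic-alcohol alkene reacts, and L-(+)-tartrate delivers oxygen to the face anti to the C4 side chain (matched case), which sets both epoxide carbons and turns any minor enantiomer from step 1 into a separable diastereomer.

Step 6
Reactants: 9 [(1S,3S,5S)-3-[(2Z)-6-methylhepta-2,5-dien-2-yl]-6-oxabicyclo[3.1.0]hexan-1-yl]methanol
Product: 10 triethyl{[(1S,3S,5S)-3-[(2Z)-6-methylhepta-2,5-dien-2-yl]-6-oxabicyclo[3.1.0]hexan-1-yl]methoxy}silane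
Conditions: Et3SiCl, imidazole, CH2Cl2, 0 °C
Reagents that add atoms: chlorotriethylsilane, CC[Si](Cl)(CC)CC
Why: Silylation of the primary alcohol, so that it cannot lactonise onto the ester made in step 7.

Step 7
Reactants: 10 triethyl{[(1S,3S,5S)-3-[(2Z)-6-methylhepta-2,5-dien-2-yl]-6-oxabicyclo[3.1.0]hexan-1-yl]methoxy}silane; 11 (2E)-but-2-en-1-yl acetate
Product: 14 (2E)-but-2-en-1-yl 2-[(1S,2R,4S)-2-hydroxy-4-[(2Z)-6-methylhepta-2,5-dien-2-yl]-2-{[(triethylsilyl)oxy]methyl}cyclopentyl]acetate, via lithium ester enolate 12 (not isolated), via diethylaluminium ester enolate 13 (not isolated)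
Conditions: 11, LiN(iPr)2, THF, −78 °C; Et2AlCl; then 10, −78 to −20 °C; aq. KNaC4H4O6
Reagents that add atoms: none
Why: Epoxide opening by an aluminium ester enolate: SN2 attack with inversion at the secondary epoxide carbon (the quaternary carbon is blocked) leaves the tertiary hydroxyl trans to the new C–C bond and puts that bond cis to the C4 side chain.

Step 8
Reactants: 14 (2E)-but-2-en-1-yl 2-[(1S,2R,4S)-2-hydroxy-4-[(2Z)-6-methylhepta-2,5-dien-2-yl]-2-{[(triethylsilyl)oxy]methyl}cyclopentyl]acetate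
Product: 18 (4S,4aS,6S,7aR)-4-[(2R)-but-3-en-2-yl]-7a-hydroxy-6-[(2Z)-6-methylhepta-2,5-dien-2-yl]hexahydrocyclopenta[c]pyran-3(1H)-one, via silyl ketene acetal 15 (not isolated), via trimethylsilyl ester 16 (not isolated), via dihydroxy acid 17 (not isolated)
Conditions: LiN(iPr)2 (3 equiv), Me3SiCl (4 equiv), THF, −78 to 25 °C; then 1 M HCl, THF, 25 °C
Reagents that add atoms: none
Why: Ireland–Claisen rearrangement: the kinetic (E)-silyl ketene acetal and the (E)-crotyl unit react through a chair transition state to give the anti pair of new stereocentres (the later cis ring pair), allylic 1,3-strain makes the allyl group add anti to the quaternary carbinol carbon, and the acid work-up removes the silyl groups and closes the cis-fused δ-lactone.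

Step 9
Reactants: 18 (4S,4aS,6S,7aR)-4-[(2R)-but-3-en-2-yl]-7a-hydroxy-6-[(2Z)-6-methylhepta-2,5-dien-2-yl]hexahydrocyclopenta[c]pyran-3(1H)-one
Product: 19 (4S,5R)-4-[(1S,2R,4S)-2-hydroxy-2-(hydroxymethyl)-4-[(2Z)-6-methylhepta-2,5-dien-2-yl]cyclopentyl]-5-methylhepta-1,6-dien-3-one
Conditions: CH2=CHMgBr (2.3 equiv), THF, −78 °C; H2O quench at −78 °C
Reagents that add atoms: vinylmagnesium bromide, C=C[Mg]Br
Why: Addition of a vinyl Grignard reagent to a δ-lactone stops after one addition at −78 °C, giving the vinyl ketone and freeing the hydroxymethyl group without touching a stereocentre.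

Step 10
Reactants: 19 (4S,5R)-4-[(1S,2R,4S)-2-hydroxy-2-(hydroxymethyl)-4-[(2Z)-6-methylhepta-2,5-dien-2-yl]cyclopentyl]-5-methylhepta-1,6-dien-3-one
Product: 20 (4R,5S)-5-[(1S,2R,4S)-2-hydroxy-2-(hydroxymethyl)-4-[(2Z)-6-methylhepta-2,5-dien-2-yl]cyclopentyl]-4-methylcyclopent-2-en-1-one
Conditions: second-generation Hoveyda–Grubbs catalyst RuCl2(1,3-dimesitylimidazolidin-2-ylidene)(=CH-C6H4-2-OiPr) (5 mol %), CH2Cl2 (5 mM), 40 °C
Reagents that add atoms: none
Why: Ring-closing metathesis of the two terminal vinyl groups closes the cyclopentenone under neutral conditions, so the epimerisable cis methyl/alkyl pair from step 8 is kept, while the trisubstituted side-chain alkenes react far more slowly.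

Step 11
Reactants: 20 (4R,5S)-5-[(1S,2R,4S)-2-hydroxy-2-(hydroxymethyl)-4-[(2Z)-6-methylhepta-2,5-dien-2-yl]cyclopentyl]-4-methylcyclopent-2-en-1-one
Product: 21 [(1R,2S,4S)-1-hydroxy-4-[(2Z)-6-methylhepta-2,5-dien-2-yl]-2-[(1S,5R)-5-methyl-2-oxocyclopent-3-en-1-yl]cyclopentyl]methyl acetate
Conditions: Ac2O (1.2 equiv), pyridine, CH2Cl2, 0 °C
Reagents that add atoms: acetic anhydride, CC(=O)OC(C)=O
Why: Selective acylation of the primary alcohol; the tertiary alcohol does not react without an acyl-transfer catalyst.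

Step 12
Reactants: 21 [(1R,2S,4S)-1-hydroxy-4-[(2Z)-6-methylhepta-2,5-dien-2-yl]-2-[(1S,5R)-5-methyl-2-oxocyclopent-3-en-1-yl]cyclopentyl]methyl acetate
Product: 22 [(1R,2S,4S)-4-[(2Z,4E)-6-hydroperoxy-6-methylhepta-2,4-dien-2-yl]-1-hydroxy-2-[(1S,5R)-5-methyl-2-oxocyclopent-3-en-1-yl]cyclopentyl]methyl acetate
Conditions: N-hydroxyphthalimide (0.5 equiv), O2 (1 atm), 2,2'-azobis(4-methoxy-2,4-dimethylvaleronitrile) (5 mol %), MeCN, 20 °C, dark, stopped near 50% conversion, 21 recycled
Reagents that add atoms: dioxygen, O=O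
Why: Proposed new method: N-hydroxyphthalimide-mediated aerobic hydroperoxidation of a trisubstituted terpenoid skipped diene under kinetic control, in which the phthalimide-N-oxyl radical abstracts the weakest (doubly allylic) hydrogen, O2 adds to the pentadienyl radical at the less hindered gem-dimethyl terminus (the ring-side terminus is twisted out of conjugation by its cis cyclopentyl group), and hydrogen transfer from N-hydroxyphthalimide traps the peroxyl radical as the tertiary hydroperoxide with a new E alkene and the Z alkene retained; the closest known chemistry is N-hydroxyphthalimide-catalysed aerobic C–H hydroperoxidation (cumene type) and the hydrogen-donor-controlled autoxidation of linoleates to (Z,E)-dienyl hydroperoxides.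

**Compound list**
1 | ethyl buta-2,3-dienoate | C=C=CC(=O)OCC | starting material
2 | but-3-en-2-one | CC(=O)C=C | starting material
3 | ethyl (4S)-4-acetylcyclopent-1-ene-1-carboxylate | CCOC(=O)C1=CC[C@H](C(C)=O)C1 | intermediate
4 | 5-bromo-2-methylpent-2-ene | CC(C)=CCCBr | starting material
5 | (4-methylpent-3-en-1-yl)triphenylphosphonium bromide | CC(C)=CCC[P+](c1ccccc1)(c1ccccc1)c1ccccc1.[Br-] | intermediate
6 | (4-methylpent-3-en-1-ylidene)triphenyl-λ5-phosphane | CC(C)=CCC=P(c1ccccc1)(c1ccccc1)c1ccccc1 | intermediate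
7 | ethyl (4S)-4-[(2Z)-6-methylhepta-2,5-dien-2-yl]cyclopent-1-ene-1-carboxylate | CCOC(=O)C1=CC[C@H](/C(C)=C\CC=C(C)C)C1 | intermediate
8 | [(4S)-4-[(2Z)-6-methylhepta-2,5-dien-2-yl]cyclopent-1-en-1-yl]methanol | OCC1=CC[C@H](/C(C)=C\CC=C(C)C)C1 | intermediate
9 | [(1S,3S,5S)-3-[(2Z)-6-methylhepta-2,5-dien-2-yl]-6-oxabicyclo[3.1.0]hexan-1-yl]methanol | OC[C@@]12C[C@@H](/C(C)=C\CC=C(C)C)C[C@@H]1O2 | intermediate
10 | triethyl{[(1S,3S,5S)-3-[(2Z)-6-methylhepta-2,5-dien-2-yl]-6-oxabicyclo[3.1.0]hexan-1-yl]methoxy}silane | CC[Si](CC)(CC)OC[C@@]12C[C@@H](/C(C)=C\CC=C(C)C)C[C@@H]1O2 | intermediate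
11 | (2E)-but-2-en-1-yl acetate | CC(=O)OC/C=C/C | starting material
12 | lithium 1-[(2E)-but-2-en-1-yloxy]ethen-1-olate | [Li]OC(=C)OC/C=C/C | intermediate
13 | diethylaluminium 1-[(2E)-but-2-en-1-yloxy]ethen-1-olate | CC[Al](CC)OC(=C)OC/C=C/C | intermediate
14 | (2E)-but-2-en-1-yl 2-[(1S,2R,4S)-2-hydroxy-4-[(2Z)-6-methylhepta-2,5-dien-2-yl]-2-{[(triethylsilyl)oxy]methyl}cyclopentyl]acetate | CC[Si](CC)(CC)OC[C@@]1(O)C[C@@H](/C(C)=C\CC=C(C)C)C[C@H]1CC(=O)OC/C=C/C | intermediate
15 | {[(1E)-1-[(2E)-but-2-en-1-yloxy]-2-[(1S,2R,4S)-4-[(2Z)-6-methylhepta-2,5-dien-2-yl]-2-{[(triethylsilyl)oxy]methyl}-2-[(trimethylsilyl)oxy]cyclopentyl]ethenyl]oxy}(trimethyl)silane | CC[Si](CC)(CC)OC[C@@]1(O[Si](C)(C)C)C[C@@H](/C(C)=C\CC=C(C)C)C[C@H]1/C=C(/O[Si](C)(C)C)OC/C=C/C | intermediate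
16 | trimethylsilyl (2S,3R)-3-methyl-2-[(1S,2R,4S)-4-[(2Z)-6-methylhepta-2,5-dien-2-yl]-2-{[(triethylsilyl)oxy]methyl}-2-[(trimethylsilyl)oxy]cyclopentyl]pent-4-enoate | CC[Si](CC)(CC)OC[C@@]1(O[Si](C)(C)C)C[C@@H](/C(C)=C\CC=C(C)C)C[C@H]1[C@@H](C(=O)O[Si](C)(C)C)[C@H](C)C=C | intermediate
17 | (2S,3R)-2-[(1S,2R,4S)-2-hydroxy-2-(hydroxymethyl)-4-[(2Z)-6-methylhepta-2,5-dien-2-yl]cyclopentyl]-3-methylpent-4-enoic acid | OC[C@@]1(O)C[C@@H](/C(C)=C\CC=C(C)C)C[C@H]1[C@@H](C(=O)O)[C@H](C)C=C | intermediate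
18 | (4S,4aS,6S,7aR)-4-[(2R)-but-3-en-2-yl]-7a-hydroxy-6-[(2Z)-6-methylhepta-2,5-dien-2-yl]hexahydrocyclopenta[c]pyran-3(1H)-one | O=C1OC[C@@]2(O)C[C@@H](/C(C)=C\CC=C(C)C)C[C@H]2[C@@H]1[C@H](C)C=C | intermediate
19 | (4S,5R)-4-[(1S,2R,4S)-2-hydroxy-2-(hydroxymethyl)-4-[(2Z)-6-methylhepta-2,5-dien-2-yl]cyclopentyl]-5-methylhepta-1,6-dien-3-one | OC[C@@]1(O)C[C@@H](/C(C)=C\CC=C(C)C)C[C@H]1[C@@H](C(=O)C=C)[C@H](C)C=C | intermediate
20 | (4R,5S)-5-[(1S,2R,4S)-2-hydroxy-2-(hydroxymethyl)-4-[(2Z)-6-methylhepta-2,5-dien-2-yl]cyclopentyl]-4-methylcyclopent-2-en-1-one | OC[C@@]1(O)C[C@@H](/C(C)=C\CC=C(C)C)C[C@H]1[C@H]1C(=O)C=C[C@H]1C | intermediate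
21 | [(1R,2S,4S)-1-hydroxy-4-[(2Z)-6-methylhepta-2,5-dien-2-yl]-2-[(1S,5R)-5-methyl-2-oxocyclopent-3-en-1-yl]cyclopentyl]methyl acetate | CC(=O)OC[C@@]1(O)C[C@@H](/C(C)=C\CC=C(C)C)C[C@H]1[C@H]1C(=O)C=C[C@H]1C | intermediate
22 | [(1R,2S,4S)-4-[(2Z,4E)-6-hydroperoxy-6-methylhepta-2,4-dien-2-yl]-1-hydroxy-2-[(1S,5R)-5-methyl-2-oxocyclopent-3-en-1-yl]cyclopentyl]methyl acetate | CC(=O)OC[C@@]1(O)C[C@@H](/C(C)=C\C=C\C(C)(C)OO)C[C@H]1[C@H]1C(=O)C=C[C@H]1C | target

**Step count**
Total step count: 12. Longest linear sequence: 11 steps (steps 1 and 3 to 12; step 2 is a one-step side branch).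

**Three steps most likely to fail**

Step 1. Methyl vinyl ketone is smaller than the acrylates and aryl enones usually used in enantioselective phosphine annulations, so the enantiomeric excess and the 4-acetyl/5-acetyl ratio may be modest; whichever catalyst antipode delivers the required sense of induction is taken. Fallback, setting out from 1 and 2 and coming back at 9: run the annulation with PPh3 to the racemic keto ester ethyl (4RS)-4-acetylcyclopent-1-ene-1-carboxylate F1. Carry it through the conditions of steps 3 and 4 to the racemic diene ester ethyl (4RS)-4-[(2Z)-6-methylhepta-2,5-dien-2-yl]cyclopent-1-ene-1-carboxylate F2 and the racemic allylic alcohol [(4RS)-4-[(2Z)-6-methylhepta-2,5-dien-2-yl]cyclopent-1-en-1-yl]methanol F3. The Sharpless epoxidation of step 5 then does the resolution: the tartrate epoxidises both enantiomers from the same absolute face, so the 4S half gives 9 and the 4R half gives the cis diastereomer [(1S,3R,5S)-3-[(2Z)-6-methylhepta-2,5-dien-2-yl]-6-oxabicyclo[3.1.0]hexan-1-yl]methanol F4, which is removed by chromatography.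

Step 7. The aluminium enolate may be too sluggish towards this hindered trisubstituted epoxide, or its Lewis acidity may trigger epoxide rearrangement. Fallback, setting out from 10 and coming back at 14: open the epoxide with the much smaller LiCH2CN (MeCN, n-BuLi, THF, −78 to 0 °C) to the hydroxy nitrile 2-[(1S,2R,4S)-2-hydroxy-4-[(2Z)-6-methylhepta-2,5-dien-2-yl]-2-{[(triethylsilyl)oxy]methyl}cyclopentyl]acetonitrile F5. Reduce with i-Bu2AlH and hydrolyse to the aldehyde 2-[(1S,2R,4S)-2-hydroxy-4-[(2Z)-6-methylhepta-2,5-dien-2-yl]-2-{[(triethylsilyl)oxy]methyl}cyclopentyl]acetaldehyde F6. Oxidise (NaClO2, NaH2PO4, 2-methylbut-2-ene) to the acid 2-[(1S,2R,4S)-2-hydroxy-4-[(2Z)-6-methylhepta-2,5-dien-2-yl]-2-{[(triethylsilyl)oxy]methyl}cyclopentyl]acetic acid F7, and esterify with (2E)-but-2-en-1-ol (carbodiimide, 4-dimethylaminopyridine) to give 14.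

Step 12 (the new step). Three things can go wrong: O2 capture at the ring-side terminus of the pentadienyl radical (regioisomeric tertiary hydroperoxide), loss of the Z geometry through reversible O2 addition, and chain oxidation of the product. Fallback, setting out from 21 and coming back at 22: the Schenck ene reaction with singlet oxygen (O2, meso-tetraphenylporphyrin, visible light, CH2Cl2, −20 °C). This pericyclic reaction removes a doubly allylic hydrogen and places oxygen on the gem-dimethyl carbon with a new E alkene; 22 is separated by chromatography from the secondary hydroperoxide and from the isomer oxygenated at the ring-side alkene. It needs no further compound (F0).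

**Further compounds**
F1 | step 1 | ethyl (4RS)-4-acetylcyclopent-1-ene-1-carboxylate | CCOC(=O)C1=CCC(C(C)=O)C1
F2 | step 1 | ethyl (4RS)-4-[(2Z)-6-methylhepta-2,5-dien-2-yl]cyclopent-1-ene-1-carboxylate | CCOC(=O)C1=CCC(/C(C)=C\CC=C(C)C)C1
F3 | step 1 | [(4RS)-4-[(2Z)-6-methylhepta-2,5-dien-2-yl]cyclopent-1-en-1-yl]methanol | OCC1=CCC(/C(C)=C\CC=C(C)C)C1
F4 | step 1 | [(1S,3R,5S)-3-[(2Z)-6-methylhepta-2,5-dien-2-yl]-6-oxabicyclo[3.1.0]hexan-1-yl]methanol | OC[C@@]12C[C@H](/C(C)=C\CC=C(C)C)C[C@@H]1O2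
F5 | step 7 | 2-[(1S,2R,4S)-2-hydroxy-4-[(2Z)-6-methylhepta-2,5-dien-2-yl]-2-{[(triethylsilyl)oxy]methyl}cyclopentyl]acetonitrile | CC[Si](CC)(CC)OC[C@@]1(O)C[C@@H](/C(C)=C\CC=C(C)C)C[C@H]1CC#N
F6 | step 7 | 2-[(1S,2R,4S)-2-hydroxy-4-[(2Z)-6-methylhepta-2,5-dien-2-yl]-2-{[(triethylsilyl)oxy]methyl}cyclopentyl]acetaldehyde | CC[Si](CC)(CC)OC[C@@]1(O)C[C@@H](/C(C)=C\CC=C(C)C)C[C@H]1CC=O
F7 | step 7 | 2-[(1S,2R,4S)-2-hydroxy-4-[(2Z)-6-methylhepta-2,5-dien-2-yl]-2-{[(triethylsilyl)oxy]methyl}cyclopentyl]acetic acid | CC[Si](CC)(CC)OC[C@@]1(O)C[C@@H](/C(C)=C\CC=C(C)C)C[C@H]1CC(=O)O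
F0 | step 12 | none | none
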